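**At the bench.** Each stirred vessel here differs from the others in how substrate and coupling partner go in.

| flask | substrate | coupling partner | time | remark |
|---|---|---|---|---|
| teal | 0.10 M (fed, over 80 min) | 0.100 M | 6.0 h | all else is in the flask from the start; the feed brings no volume worth counting |
| violet | 0.10 M (in portions, 3, over 80 min) | 0.100 M | 6.0 h | first portion at the start, last at 80 min |
| ochre | 0.10 M | 0.100 M | 6.0 h | everything together at the start |
| grey | 0.10 M | 0.100 M (fed, over 80 min) | 6.0 h | all else is in the flask from the start; the feed brings no volume worth counting |

1. which flask leads in share of target in target plus side product ("all alike" within 1.5 percentage points) (teal / violet / ochre / grey / all alike)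
2. share of target in target plus side product at the end, teal
3. share of target in target plus side product at the end, violet
4. share of target in target plus side product at the end, ochre
5. share of target in target plus side product at the end, grey

- in percentages every species weighs as the substrate in it: one side product counts as two
- for target the crystals are counted in
- a step written with two of one species runs at k times the square of its concentration and takes two of it each time
- as a solid, counted per litre of solution: crystals
- run time (teal): 6.0 h

**What stands.** Where crystals of target lie, I freeze dissolved target at its solubility, 4.3 mM. Crystals dissolve with a coefficient of 0.0082 /s, and full-charge coupling partner removes dissolved target with a first-order constant of 0.00120 /s, so supply is faster. With substrate no longer taking it, coupling partner then decays as a pseudo-first-order species. The partner clock 5.38 h is the lifetime of coupling partner against target held at solubility.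

**Not to touch.** Each turn of over-reaction takes one coupling partner and one target. My rule is to set crystals against the coupling partner left. Where crystals are fewer and substrate no longer makes target, they are heading for zero. Over 6.0 h with crystals still lying, coupling partner on this clock falls to 32.8% of itself. My reckoning stops there, and I commit to no share.

**The forecast.** It puts teal at 40%, violet at 33%, ochre at 4% and grey at 0.1%, with teal leading. Its grounds: “the leftover partner steadily pulls target out of solution and the crystals redissolve to replace it”.

**The result.** The simulation gives teal 41.9%, violet 34.0%, ochre 6.61% and grey 0%, with teal leading.

    substrate + coupling partner → target (k1 = 0.013 /M/s)
    2 substrate → side product (k2 = 0.018 /M/s)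
    crystals ⇌ target, rate k3*(cs3 - [target]) while solid is left; crystals form when [target] > cs3 (cs3 = 4.3 mM, k3 = 0.0082 /s)
    coupling partner + target → over-reaction product (k4 = 0.012 /M/s)

**Crystals against partner.** The charges are equal, 0.10 M and 0.100 M, so the percentages compare directly. At 3.00 h, teal holds crystals 30.9% against coupling partner 17.4%, more crystals than partner. Ochre at 3.00 h holds crystals 12.6% against coupling partner 30.7%, fewer crystals than partner. The clock takes teal's coupling partner to 9.96% by 6.00 h, and the reading is 9.46%, with crystals 24.7% left. For ochre, the clock gives an estimate of 2.84 h more to consume those crystals. At 6.00 h, ochre reads crystals 0% and target 4.03%.

The constants used here were chosen freely; the result is computed.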